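**Remark (assumption):** the SMILES is read as the trans lactone (3R,4R)-4-(3,4-dimethoxybenzyl)-3-(3-hydroxy-4,5-dimethoxybenzyl)oxolan-2-one. Compounds 1, 5, 6 and 11 (as a THF solution) are taken as purchasable.

## Analysis of the target

The target is a dibenzylbutyrolactone lignan with a single oxolan-2-one ring (O1, C2=O, C3, C4, C5H2). C3 carries a 3-hydroxy-4,5-dimethoxybenzyl arm through C7, and C4 carries a 3,4-dimethoxybenzyl arm through C7′. The two stereocentres are contiguous, both R, and the arms are trans. C3 is α to the carbonyl and epimerisable, and trans is the thermodynamically preferred arrangement. C4 is not epimerisable and must be set absolutely. Sensitive groups are the one free phenol, two electron-rich arenes, the base-labile lactone and the acidic C3–H. The ring is not the hard part: the two arms are electronically almost identical, yet each must sit on a defined carbon of an unsymmetrical lactone, so C2 and C5 must be told apart from the start. The feature that invites the strategy is the triad C3–C4–C7′. C3 is flanked by the acceptor C2=O and C7′ bears an aryl group, which is the retron of a homoconjugate opening of a cyclopropane (C3–C4–C7′) fused to the lactone ring. The opening leaves an enolate at C3, exactly where the second arm has to go.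

## Retrosynthetic reasoning

Target 16 is traced to its O-benzyl ether 15. The phenol is the only protic site and must be masked through the organometallic and enolate steps; hydrogenolysis at the end is neutral and leaves C3 alone.

Lactone 15 is traced to the α-methoxycarbonyl lactone 13 by replacing C3–H with C3–CO2Me. The ester is the second acceptor that the key step needs. Its removal generates the C3 enolate once more, so C3 can be set under thermodynamic control to trans.

In 13 two bonds are cut at once, aryl–C7′ and C3–C7, and C3–C7′ is reconnected. This gives the cyclopropane-fused lactone 10, the aryl Grignard 11 and the benzylic bromide 4. The cut is made here because the β-arm is then not brought in as a benzyl unit: C7′ is the cyclopropane methylene and the aryl ring arrives as a nucleophile. C2 and C5 are already distinct in 10, so the nucleophilic aryl must end on the C4 arm and the electrophilic benzyl on C3. The forward reaction has to open the three-membered ring at its CH2 only and alkylate the resulting enolate on carbon.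

Bicycle 10 is cut at both cyclopropane bonds to C1 and at the lactone C–O bond, giving dimethyl malonate 5 and (R)-epichlorohydrin 6. One operation delivers the ring, both acceptors and the C4 stereocentre from a cheap C3 chiral-pool unit.

Bromide 4 comes from alcohol 3, aldehyde 2 and the commercial phenol aldehyde 1 by functional-group changes only.

## Alternatives that were turned down

Alternative 1: the textbook route cuts C3–C7. The forward key step is trans-selective alkylation of the lithium enolate of (4R)-4-(3,4-dimethoxybenzyl)dihydrofuran-2(3H)-one A1 with bromide 4. A1 would come from a Stobbe condensation, an asymmetric hydrogenation of the itaconate half-ester and a chemoselective reduction. It was turned down because it is the route most chemists would draw first and its key step makes one bond. C4 depends on a pressure hydrogenation with a precious-metal catalyst, and the C2/C5 distinction depends on reducing an ester beside an acid. It is no shorter than the chosen route.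

Alternative 2: cut the O1–C5 bond by ring expansion. The forward key step is an enantioselective Baeyer–Villiger oxidation of the prochiral 3-(3,4-dimethoxybenzyl)cyclobutan-1-one A2, made by ketene [2+2] cycloaddition to an allylarene and dechlorination, giving A1. It was turned down because the catalyst must distinguish two enantiotopic CH2 groups remote from the substituent. The veratryl ring is exposed to a peroxide oxidant. After the ring expansion the C3 arm still needs the alkylation of Alternative 1, so the sequence is longer.

Alternative 3: cut the central C3–C4 bond. The forward key step is an oxidative hetero-coupling of two different 3-arylpropanoyl enolates on chiral auxiliaries, giving after cleavage (2R,3R)-2-[3-(benzyloxy)-4,5-dimethoxybenzyl]-3-(3,4-dimethoxybenzyl)butanedioic acid A3, then reduction of one carboxyl to C5. It was turned down because the two enolates have nearly the same oxidation potential, so homo- and hetero-coupling would be statistical. The two carboxyl groups of A3 differ only in remote ring substituents, so nothing directs the reduction to the C4 side and a regioisomeric lactone must be expected. Two stoichiometric auxiliaries are also consumed.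

Key step: step 5

## Route

Step 1
Reactants: 1 3-hydroxy-4,5-dimethoxybenzaldehyde
Product: 2 3-(benzyloxy)-4,5-dimethoxybenzaldehyde
Conditions: BnBr, K2CO3, DMF, rt
Reagents that add atoms: benzyl bromide, BrCc1ccccc1
Why: Williamson etherification of the phenoxide; the aldehyde is inert and the only acidic proton is masked before the organometallic steps.

Step 2
Reactants: 2 3-(benzyloxy)-4,5-dimethoxybenzaldehyde
Product: 3 [3-(benzyloxy)-4,5-dimethoxyphenyl]methanol
Conditions: NaBH4, MeOH, 0 °C
Reagents that add atoms: none
Why: Borohydride reduction of an aryl aldehyde; the ethers are untouched.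

Step 3
Reactants: 3 [3-(benzyloxy)-4,5-dimethoxyphenyl]methanol
Product: 4 1-(benzyloxy)-5-(bromomethyl)-2,3-dimethoxybenzene
Conditions: PBr3, CH2Cl2, 0 °C
Reagents that add atoms: phosphorus tribromide, BrP(Br)Br
Why: Bromination of a benzylic alcohol through its phosphite ester with SN2 displacement by bromide; the electron-rich bromide should be used promptly.

Step 4
Reactants: 5 dimethyl malonate; 6 (R)-epichlorohydrin
Product: 10 methyl (1S,5R)-2-oxo-3-oxabicyclo[3.1.0]hexane-1-carboxylate, via chlorohydrin malonate 7 (not isolated), via epoxy malonate 8 (not isolated), via cyclopropylcarbinol diester 9 (not isolated)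
Conditions: NaOMe, MeOH, 0 °C to reflux
Reagents that add atoms: none
Why: Tandem malonate alkylation, cyclopropanation and lactonisation: the malonate opens the epoxide at CH2 to give 7, the alkoxide closes to epoxide 8, and the malonate anion opens 8 at the stereogenic carbon (3-exo-tet SN2, inversion) to give 9, which lactonises onto the cis ester. C5 of 10 derives from 6 through this single inversion and C1 follows from the obligatory cis ring fusion.

Step 5
Reactants: 10 methyl (1S,5R)-2-oxo-3-oxabicyclo[3.1.0]hexane-1-carboxylate; 11 3,4-dimethoxyphenylmagnesium bromide; 4 1-(benzyloxy)-5-(bromomethyl)-2,3-dimethoxybenzene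
Product: 13 methyl (3R,4R)-3-[3-(benzyloxy)-4,5-dimethoxybenzyl]-4-(3,4-dimethoxybenzyl)-2-oxotetrahydrofuran-3-carboxylate, via bromomagnesium enolate 12 (not isolated)
Conditions: CuI (10 mol%), THF, −30 to 0 °C; then 4, DMPU, Bu4NI (cat.), 0 to 45 °C
Reagents that add atoms: none
Why: Strain-release homoconjugate addition followed by enolate alkylation, three components in one pot. The Grignard and catalytic CuI give an arylcuprate that attacks the cyclopropane methylene C6 of 10 in an SN2-like oxidative addition, with the C1–C6 bond leaving as the doubly stabilised enolate; reductive elimination from copper forms the aryl–C7′ bond and releases enolate 12. The closest known reaction type is the copper-catalysed Grignard opening of cyclopropane-1,1-dicarbonyl compounds, established on 2-oxo-3-oxabicyclo[3.1.0]hexane-1-carboxylates as a route to 4-substituted butyrolactones, combined with the classical C-benzylation of α-alkoxycarbonyl lactone enolates. No ring is closed; the three-membered ring is opened and the lactone ring of 10 is kept. Attack at C6 and not at the ring-fusion carbon C5 is secured by the substrate, since C6 is an unhindered CH2 and C5 is tertiary; 1,2-addition to the carbonyl groups is suppressed by copper catalysis, low temperature and slow addition of 11. C4 of 13 is the untouched C5 of 10 and keeps its R configuration. The quaternary C3 should form by approach of 4 anti to the C4 arm, but this selectivity is not needed because C3 is reset in step 6. DMPU loosens the magnesium chelate so that the benzylic bromide alkylates on carbon, and 11 is kept near one equivalent so that little remains to couple with 4.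

Step 6
Reactants: 13 methyl (3R,4R)-3-[3-(benzyloxy)-4,5-dimethoxybenzyl]-4-(3,4-dimethoxybenzyl)-2-oxotetrahydrofuran-3-carboxylate
Product: 15 (3R,4R)-3-[3-(benzyloxy)-4,5-dimethoxybenzyl]-4-(3,4-dimethoxybenzyl)dihydrofuran-2(3H)-one, via cis-lactone 14 (not isolated)
Conditions: LiCl, H2O, DMSO, 150 °C; then DBU, 100 °C; aq. HCl work-up
Reagents that add atoms: none
Why: Krapcho dealkoxycarbonylation: chloride attacks the ester methyl, CO2 is lost and the lactone enolate is protonated by water, kinetically anti to the C4 arm, which should favour cis-lactone 14. DBU-mediated enolisation then equilibrates C3 to the more stable trans lactone 15; C4 is not acidic and stays R, and the acidic work-up recloses any opened lactone.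

Step 7
Reactants: 15 (3R,4R)-3-[3-(benzyloxy)-4,5-dimethoxybenzyl]-4-(3,4-dimethoxybenzyl)dihydrofuran-2(3H)-one
Product: 16 (3R,4R)-4-(3,4-dimethoxybenzyl)-3-(3-hydroxy-4,5-dimethoxybenzyl)dihydrofuran-2(3H)-one (CNP0246971.1)
Conditions: H2 (1 atm), 10% Pd/C, EtOAc–EtOH, rt
Reagents that add atoms: none
Why: Hydrogenolysis of the benzyl aryl ether under neutral conditions; the lactone, the methyl ethers and both stereocentres are not affected.

## Compound list

1 | 3-hydroxy-4,5-dimethoxybenzaldehyde | COc1cc(C=O)cc(O)c1OC | starting material
2 | 3-(benzyloxy)-4,5-dimethoxybenzaldehyde | COc1cc(C=O)cc(OCc2ccccc2)c1OC | intermediate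
3 | [3-(benzyloxy)-4,5-dimethoxyphenyl]methanol | COc1cc(CO)cc(OCc2ccccc2)c1OC | intermediate
4 | 1-(benzyloxy)-5-(bromomethyl)-2,3-dimethoxybenzene | COc1cc(CBr)cc(OCc2ccccc2)c1OC | intermediate
5 | dimethyl malonate | COC(=O)CC(=O)OC | starting material
6 | (R)-epichlorohydrin | ClC[C@H]1CO1 | starting material
7 | dimethyl 2-[(2R)-3-chloro-2-hydroxypropyl]propanedioate (present as its sodium alkoxide) | ClC[C@H](O)CC(C(=O)OC)C(=O)OC | intermediate
8 | dimethyl 2-{[(2R)-oxiran-2-yl]methyl}propanedioate | C1[C@H](O1)CC(C(=O)OC)C(=O)OC | intermediate
9 | dimethyl (2R)-2-(hydroxymethyl)cyclopropane-1,1-dicarboxylate (present as its sodium alkoxide) | C1[C@@H](CO)C1(C(=O)OC)C(=O)OC | intermediate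
10 | methyl (1S,5R)-2-oxo-3-oxabicyclo[3.1.0]hexane-1-carboxylate | COC(=O)[C@]12C[C@H]1COC2=O | intermediate
11 | 3,4-dimethoxyphenylmagnesium bromide | COc1ccc([Mg]Br)cc1OC | starting material
12 | bromomagnesium enolate of methyl (4R)-4-(3,4-dimethoxybenzyl)-2-oxotetrahydrofuran-3-carboxylate | COc1ccc(C[C@H]2COC(O[Mg]Br)=C2C(=O)OC)cc1OC | intermediate
13 | methyl (3R,4R)-3-[3-(benzyloxy)-4,5-dimethoxybenzyl]-4-(3,4-dimethoxybenzyl)-2-oxotetrahydrofuran-3-carboxylate | COc1ccc(C[C@H]2COC(=O)[C@@]2(Cc2cc(OCc3ccccc3)c(OC)c(OC)c2)C(=O)OC)cc1OC | intermediate
14 | (3S,4R)-3-[3-(benzyloxy)-4,5-dimethoxybenzyl]-4-(3,4-dimethoxybenzyl)dihydrofuran-2(3H)-one (cis) | COc1ccc(C[C@H]2COC(=O)[C@H]2Cc2cc(OCc3ccccc3)c(OC)c(OC)c2)cc1OC | intermediate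
15 | (3R,4R)-3-[3-(benzyloxy)-4,5-dimethoxybenzyl]-4-(3,4-dimethoxybenzyl)dihydrofuran-2(3H)-one (trans) | COc1ccc(C[C@H]2COC(=O)[C@@H]2Cc2cc(OCc3ccccc3)c(OC)c(OC)c2)cc1OC | intermediate
16 | (3R,4R)-4-(3,4-dimethoxybenzyl)-3-(3-hydroxy-4,5-dimethoxybenzyl)dihydrofuran-2(3H)-one | COc1ccc(C[C@H]2COC(=O)[C@@H]2Cc2cc(O)c(OC)c(OC)c2)cc1OC | target

## Step count and risks

Total step count: 7. Longest linear sequence: 6 steps (1 → 2 → 3 → 4 → 13 → 15 → 16); the branch from 5 and 6 joins at step 5 after one step.

Step 5 (key step). The aryl Grignard may add to the lactone or ester carbonyl instead of opening the cyclopropane. The chelated magnesium enolate may alkylate too slowly, so that it is only protonated on quench. Residual Grignard may couple with the benzylic bromide under copper. Fallback, from 10: the copper-catalysed opening with 11 is run alone and quenched to give methyl (3S,4R)-4-(3,4-dimethoxybenzyl)-2-oxotetrahydrofuran-3-carboxylate F1. Krapcho dealkoxycarbonylation (LiCl, wet DMSO, 150 °C) gives (4R)-4-(3,4-dimethoxybenzyl)dihydrofuran-2(3H)-one F2, which is the same compound as A1. Its lithium enolate (LiHMDS, THF, −78 °C) is alkylated with 4 anti to the C4 arm, which should give the trans lactone directly, and the route is rejoined at 15.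

Step 6. Dealkoxycarbonylation at the crowded quaternary centre may be slow. Chloride may open the lactone at C5 at 150 °C. Equilibration of C3 may stop short of completion. Fallback, from 13: saponification (LiOH, aq. THF–MeOH, 60 °C) cleaves the ester and opens the lactone, giving after acidification 2-{[3-(benzyloxy)-4,5-dimethoxyphenyl]methyl}-2-[(2R)-1-(3,4-dimethoxyphenyl)-3-hydroxypropan-2-yl]propanedioic acid F3. Heating F3 in toluene–AcOH at 110 °C relactonises and decarboxylates it to a mixture of 14 and 15, and DBU equilibration then returns the route at 15.

Step 4. Enantiomeric purity may be eroded, because direct displacement of chloride competes with epoxide opening and leads to the mirror-image bicycle. The epoxide may also oligomerise. Fallback, from 5: sodium dimethyl malonate (NaH, THF, 0 °C) is alkylated with (S)-glycidyl trifluoromethanesulfonate F4, made from commercial (R)-glycidol with Tf2O and 2,6-lutidine. The C–C bond then forms by direct SN2 at the sulfonate carbon and 8 arises without passing through 7. NaOMe closes 8 through 9 as in the main route, which is rejoined at 10.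

## Further compounds

F1 | step 5 | methyl (3S,4R)-4-(3,4-dimethoxybenzyl)-2-oxotetrahydrofuran-3-carboxylate | COc1ccc(C[C@H]2COC(=O)[C@@H]2C(=O)OC)cc1OC
F2 | step 5 | (4R)-4-(3,4-dimethoxybenzyl)dihydrofuran-2(3H)-one | COc1ccc(C[C@H]2COC(=O)C2)cc1OC
F3 | step 6 | 2-{[3-(benzyloxy)-4,5-dimethoxyphenyl]methyl}-2-[(2R)-1-(3,4-dimethoxyphenyl)-3-hydroxypropan-2-yl]propanedioic acid | COc1ccc(C[C@@H](CO)C(Cc2cc(OCc3ccccc3)c(OC)c(OC)c2)(C(=O)O)C(=O)O)cc1OC
F4 | step 4 | (S)-glycidyl trifluoromethanesulfonate | C1[C@H](O1)COS(=O)(=O)C(F)(F)F
A1 | alternative 1 | (4R)-4-(3,4-dimethoxybenzyl)dihydrofuran-2(3H)-one | COc1ccc(C[C@H]2COC(=O)C2)cc1OC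
A2 | alternative 2 | 3-(3,4-dimethoxybenzyl)cyclobutan-1-one | COc1ccc(CC2CC(=O)C2)cc1OC
A3 | alternative 3 | (2R,3R)-2-[3-(benzyloxy)-4,5-dimethoxybenzyl]-3-(3,4-dimethoxybenzyl)butanedioic acid | COc1ccc(C[C@@H](C(=O)O)[C@@H](Cc2cc(OCc3ccccc3)c(OC)c(OC)c2)C(=O)O)cc1OC
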